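Ring B (C5–C10; C5=C6 alkene, C8 and C10 methines, quaternary C9) is made by Favorskii contraction of a cycloheptenone in which the future benzylic carbon C11 is the ring carbonyl, bonded to both C8 and C9. A (4+3) cycloaddition of 6,6-dimethyl-1-vinylcyclohexene with the oxyallyl cation from 1,1,3-trichloroacetone gives the 9,9-dichloro ketone; hydroxide then expels C11 as a carboxyl group on C9 while forming the C8–C9 bond as an alkene. The dienoic acid is resolved, acylates an aryllithium, and a cuprate addition/enolate methylation sets C8 and C9 from C10. Deoxygenation, formylation, sulfation and debenzylation finish the target.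

Key step: step 4

Remark: atom labels follow the drimane convention (ring A = C1–C5 and C10, gem-dimethyl at C4; ring B = C5–C10; C11 = benzylic carbon; primed numbers = arene).
Assumption: the target is drawn as the free aryl hydrogen sulfate; it is carried as its sodium salt and set free only by cold stoichiometric acidification in the last step.
Remark: absolute configuration comes from a classical resolution at step 5; all later stereocentres are set by substrate control from C10.

Step 1
Reactants: 1 2,2-dimethylcyclohexan-1-one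
Product: 2 2,2-dimethyl-1-vinylcyclohexan-1-ol (racemic)
Conditions: CH2=CHMgBr, THF, 0 °C → rt; aq. NH4Cl
Reagents that add atoms: vinylmagnesium bromide, C=C[Mg]Br
Why: Grignard 1,2-addition to the hindered ketone gives the tertiary allylic alcohol, whose racemic stereocentre is destroyed in the next step.

Step 2
Reactants: 2 2,2-dimethyl-1-vinylcyclohexan-1-ol
Product: 3 6,6-dimethyl-1-vinylcyclohex-1-ene
Conditions: p-TsOH·H2O (cat.), benzene, reflux, water separator
Reagents that add atoms: none
Why: Acid-catalysed E1 dehydration can lose a ring proton only from the CH2 side (the other neighbour is quaternary), giving the conjugated diene whose gem-dimethyl group disfavours the s-trans rotamer.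

Step 3
Reactants: 3 6,6-dimethyl-1-vinylcyclohex-1-ene (excess); 4 1,1,3-trichloropropan-2-one
Product: 6 rac-9,9-dichloro-4,4-dimethyl-1,2,3,4,6,7,9,9a-octahydro-8H-benzo[7]annulen-8-one, via dichloro-oxyallyl cation 5 (not isolated)
Conditions: Et3N, CF3CH2OH/Et2O, 0 °C → rt
Reagents that add atoms: none
Why: Base-induced ionisation of 4 in the fluoroalcohol gives oxyallyl cation 5, which should undergo (4+3) cycloaddition with the diene so that its unsubstituted, softer terminus bonds to the terminal vinyl carbon C7 and the CCl2 terminus to C10, creating the C5=C6 alkene and the single (racemic) stereocentre C10.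

Step 4
Reactants: 6 rac-9,9-dichloro ketone
Product: 8 rac-5,5-dimethyl-3,5,6,7,8,8a-hexahydronaphthalene-1-carboxylic acid, via chlorocyclopropanone 7 (not isolated)
Conditions: NaOH (2 M aq.), THF, 0 °C → rt; then cold 1 M HCl to pH 3
Reagents that add atoms: sodium hydroxide, [Na+].[OH-]
Why: Hydroxide deprotonates C8, the enolate displaces one chloride at C9 to give chlorocyclopropanone 7, hydroxide adds to the carbonyl carbon C11, and the C11–C8 bond breaks as the second chloride leaves C9, so the seven-membered ring loses C11 and becomes ring B with C11 as the carboxyl group on C9 and a C8=C9 double bond. This is the Favorskii rearrangement of an α,α-dihalo ketone to a ring-contracted α,β-unsaturated acid. The only ring closed is the transient cyclopropanone (3-exo-tet enolate alkylation); ring B itself results from that C8–C9 bond plus the fragmentation. No stereocentre is formed and C10 is not touched. Regiocontrol (carboxyl on C9, not C8) is secured because both chlorides sit on C9 and only C8 carries α-hydrogens. The skipped 1,4-diene should survive because the product is a carboxylate, which resists γ-deprotonation, and the reaction is run cold.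

Step 5
Reactants: 8 rac-5,5-dimethyl-3,5,6,7,8,8a-hexahydronaphthalene-1-carboxylic acid
Product: 9 (8aR)-5,5-dimethyl-3,5,6,7,8,8a-hexahydronaphthalene-1-carboxylic acid
Conditions: 1-phenylethylamine (0.55 equiv), EtOAc/acetone, recrystallise the salt; cold 1 M HCl, extract; ee checked by chiral HPLC
Reagents that add atoms: none
Why: Classical resolution through diastereomeric ammonium carboxylate salts fixes C10 as (8aR), the only stereocentre present; the amine antipode is to be chosen by screening for the less soluble salt of the (8aR)-acid.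

Step 6
Reactants: 10 3,4-bis(benzyloxy)benzaldehyde
Product: 12 3,4-bis(benzyloxy)phenol, via aryl formate 11 (not isolated)
Conditions: mCPBA, CH2Cl2, 0 °C → rt; then K2CO3 (cat.), MeOH, rt
Reagents that add atoms: 3-chloroperoxybenzoic acid, OOC(=O)c1cccc(Cl)c1
Why: Baeyer–Villiger oxidation with aryl migration (Dakin-type) converts the electron-rich aryl aldehyde into formate 11, which is methanolysed to the phenol.

Step 7
Reactants: 12 3,4-bis(benzyloxy)phenol
Product: 13 4,5-bis(benzyloxy)-2-bromophenol
Conditions: NBS, MeCN, 0 °C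
Reagents that add atoms: N-bromosuccinimide, O=C1CCC(=O)N1Br
Why: Electrophilic aromatic bromination should occur ortho to the free hydroxyl and para to a benzyloxy group, the less hindered of the two ortho positions.

Step 8
Reactants: 13 4,5-bis(benzyloxy)-2-bromophenol
Product: 14 1,2-bis(benzyloxy)-4-bromo-5-(methoxymethoxy)benzene
Conditions: MOMCl, i-Pr2NEt, CH2Cl2, 0 °C → rt
Reagents that add atoms: chloromethyl methyl ether, COCCl
Why: O-alkylation (Williamson-type) installs the methoxymethyl ether, which later directs metalation and can be removed without touching the benzyl ethers.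

Step 9
Reactants: 9 (8aR)-acid; 14 aryl bromide
Product: 17 [4,5-bis(benzyloxy)-2-(methoxymethoxy)phenyl][(8aR)-5,5-dimethyl-3,5,6,7,8,8a-hexahydronaphthalen-1-yl]methanone, via aryllithium 15 (not isolated), via lithium carboxylate 16 (not isolated)
Conditions: 14, n-BuLi, THF, −78 °C; separately 9, n-BuLi (1.0 equiv), THF, −78 °C; combine, −78 → 0 °C; aq. NH4Cl
Reagents that add atoms: none
Why: Bromine–lithium exchange gives aryllithium 15, which adds once to lithium carboxylate 16; the dilithium gem-diolate persists until work-up, so the aryl ketone should form without over-addition (organolithium–carboxylate ketone synthesis).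

Step 10
Reactants: 17 dienyl aryl ketone
Product: 19 [4,5-bis(benzyloxy)-2-(methoxymethoxy)phenyl][(1R,2R,8aR)-1,2,5,5-tetramethyl-1,2,3,5,6,7,8,8a-octahydronaphthalen-1-yl]methanone, via lithium enolate 18 (not isolated)
Conditions: Me2CuLi (from MeLi and CuI), Et2O/THF, −78 → −20 °C; then MeI, HMPA, −20 °C → rt
Reagents that add atoms: lithium dimethylcuprate, [Li+].C[Cu-]C; iodomethane, CI
Why: Cuprate 1,4-addition should deliver methyl axially to C8 on the face anti to the C1 methylene of the neighbouring stereocentre C10 (8-methyl cis to H-10), and enolate 18 should be C-methylated anti to that new methyl (trans vicinal dialkylation), placing C11, the C8 methyl and H-10 on one face of ring B.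

Step 11
Reactants: 19 aryl ketone
Product: 20 [4,5-bis(benzyloxy)-2-(methoxymethoxy)phenyl][(1R,2R,8aR)-1,2,5,5-tetramethyl-1,2,3,5,6,7,8,8a-octahydronaphthalen-1-yl]methanol (both C11 epimers)
Conditions: LiAlH4, THF, 0 °C → rt; aqueous NaOH work-up
Reagents that add atoms: none
Why: Hydride reduction of the hindered aryl ketone gives the benzylic alcohol; both C11 epimers are carried on because C11 becomes CH2.

Step 12
Reactants: 20 benzylic alcohol
Product: 21 (1R,2R,8aS)-1-{[4,5-bis(benzyloxy)-2-(methoxymethoxy)phenyl]methyl}-1,2,5,5-tetramethyl-1,2,3,5,6,7,8,8a-octahydronaphthalene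
Conditions: Et3SiH, CF3CO2H, CH2Cl2, −40 °C
Reagents that add atoms: none
Why: Ionic hydrogenation: the benzylic cation, stabilised by three alkoxy groups, forms at −40 °C and should be trapped by the silane faster than a 1,2-alkyl shift from C9 or protonation of the C5=C6 alkene can occur.

Step 13
Reactants: 21 arene
Product: 24 2,3-bis(benzyloxy)-6-hydroxy-5-{[(1R,2R,8aS)-1,2,5,5-tetramethyl-1,2,3,5,6,7,8,8a-octahydronaphthalen-1-yl]methyl}benzaldehyde, via aryllithium 22 (not isolated), via MOM-protected aldehyde 23 (not isolated)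
Conditions: s-BuLi, TMEDA, THF, −78 °C; DMF, −78 °C → rt; then 3 M HCl, THF/MeOH, rt
Reagents that add atoms: N,N-dimethylformamide, CN(C)C=O
Why: Directed ortho-metalation should occur at the only ring position flanked by two directing oxygens (OMOM and OBn), formylation follows, and the methoxymethyl ether ortho to the new formyl group is hydrolysed by the acidic work-up.

Step 14
Reactants: 24 salicylaldehyde
Product: 25 sodium 3,4-bis(benzyloxy)-2-formyl-6-{[(1R,2R,8aS)-1,2,5,5-tetramethyl-1,2,3,5,6,7,8,8a-octahydronaphthalen-1-yl]methyl}phenyl sulfate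
Conditions: SO3·pyridine, pyridine, 50 °C; then aq. NaHCO3
Reagents that add atoms: sulfur trioxide–pyridine complex, [O-]S(=O)(=O)[n+]1ccccc1; sodium hydrogencarbonate, [Na+].OC([O-])=O
Why: O-sulfation of the single free phenol; the two catechol oxygens are blocked as benzyl ethers, which secures the site of sulfation.

Step 15
Reactants: 25 sodium aryl sulfate
Product: 26 2,3-dihydroxy-6-(sulfooxy)-5-{[(1R,2R,8aS)-1,2,5,5-tetramethyl-1,2,3,5,6,7,8,8a-octahydronaphthalen-1-yl]methyl}benzaldehyde (target)
Conditions: H2 (1 atm), palladium on carbon (Pd/C, 10%), EtOAc/MeOH, rt, stopped when the mono-benzyl ether is consumed; filter; 1 M HCl (1.0 equiv), 0 °C; lyophilise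
Reagents that add atoms: none
Why: Hydrogenolysis of the two aryl benzyl ethers should be faster than reduction of the hydrogen-bonded aryl aldehyde or the hindered trisubstituted C5=C6 alkene, the aryl sulfate is inert to H2/Pd, and cold stoichiometric acid liberates the hydrogen sulfate.

Compound list
1 | 2,2-dimethylcyclohexan-1-one | CC1(C)CCCCC1=O | starting material
2 | 2,2-dimethyl-1-vinylcyclohexan-1-ol (racemic) | C=CC1(O)CCCCC1(C)C | intermediate
3 | 6,6-dimethyl-1-vinylcyclohex-1-ene | C=CC1=CCCCC1(C)C | intermediate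
4 | 1,1,3-trichloropropan-2-one | ClCC(=O)C(Cl)Cl | starting material
5 | 1,1-dichloro-2-oxidoallyl cation (oxyallyl cation) | [CH2+]C([O-])=C(Cl)Cl | intermediate
6 | rac-9,9-dichloro-4,4-dimethyl-1,2,3,4,6,7,9,9a-octahydro-8H-benzo[7]annulen-8-one (C4a=C5 alkene) | O=C1CCC=C2C(CCCC2(C)C)C1(Cl)Cl | intermediate
7 | chlorocyclopropanone bridging C8 and C9 (C11 as cyclopropanone carbonyl, chlorine on C9; racemic) | O=C1C2CC=C3C(CCCC3(C)C)C12Cl | intermediate
8 | rac-5,5-dimethyl-3,5,6,7,8,8a-hexahydronaphthalene-1-carboxylic acid | OC(=O)C1=CCC=C2C1CCCC2(C)C | intermediate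
9 | (8aR)-5,5-dimethyl-3,5,6,7,8,8a-hexahydronaphthalene-1-carboxylic acid | OC(=O)C1=CCC=C2[C@H]1CCCC2(C)C | intermediate
10 | 3,4-bis(benzyloxy)benzaldehyde | O=Cc1ccc(OCc2ccccc2)c(OCc2ccccc2)c1 | starting material
11 | 3,4-bis(benzyloxy)phenyl formate | O=COc1ccc(OCc2ccccc2)c(OCc2ccccc2)c1 | intermediate
12 | 3,4-bis(benzyloxy)phenol | Oc1ccc(OCc2ccccc2)c(OCc2ccccc2)c1 | intermediate
13 | 4,5-bis(benzyloxy)-2-bromophenol | Oc1cc(OCc2ccccc2)c(OCc2ccccc2)cc1Br | intermediate
14 | 1,2-bis(benzyloxy)-4-bromo-5-(methoxymethoxy)benzene | COCOc1cc(OCc2ccccc2)c(OCc2ccccc2)cc1Br | intermediate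
15 | [4,5-bis(benzyloxy)-2-(methoxymethoxy)phenyl]lithium | COCOc1cc(OCc2ccccc2)c(OCc2ccccc2)cc1[Li] | intermediate
16 | lithium (8aR)-5,5-dimethyl-3,5,6,7,8,8a-hexahydronaphthalene-1-carboxylate | [Li+].[O-]C(=O)C1=CCC=C2[C@H]1CCCC2(C)C | intermediate
17 | [4,5-bis(benzyloxy)-2-(methoxymethoxy)phenyl][(8aR)-5,5-dimethyl-3,5,6,7,8,8a-hexahydronaphthalen-1-yl]methanone | COCOc1cc(OCc2ccccc2)c(OCc2ccccc2)cc1C(=O)C1=CCC=C2[C@H]1CCCC2(C)C | intermediate
18 | lithium enolate of the (2R,8aR)-2,5,5-trimethyl-octahydronaphthalen-1-yl aryl ketone (C9=C11 enolate, geometry not defined) | C[C@@H]1CC=C2[C@@H](CCCC2(C)C)C1=C(O[Li])c1cc(OCc3ccccc3)c(OCc3ccccc3)cc1OCOC | intermediate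
19 | [4,5-bis(benzyloxy)-2-(methoxymethoxy)phenyl][(1R,2R,8aR)-1,2,5,5-tetramethyl-1,2,3,5,6,7,8,8a-octahydronaphthalen-1-yl]methanone | C[C@@H]1CC=C2[C@@H](CCCC2(C)C)[C@]1(C)C(=O)c1cc(OCc3ccccc3)c(OCc3ccccc3)cc1OCOC | intermediate
20 | [4,5-bis(benzyloxy)-2-(methoxymethoxy)phenyl][(1R,2R,8aR)-1,2,5,5-tetramethyl-1,2,3,5,6,7,8,8a-octahydronaphthalen-1-yl]methanol (both carbinol epimers) | C[C@@H]1CC=C2[C@@H](CCCC2(C)C)[C@]1(C)C(O)c1cc(OCc3ccccc3)c(OCc3ccccc3)cc1OCOC | intermediate
21 | (1R,2R,8aS)-1-{[4,5-bis(benzyloxy)-2-(methoxymethoxy)phenyl]methyl}-1,2,5,5-tetramethyl-1,2,3,5,6,7,8,8a-octahydronaphthalene | C[C@@H]1CC=C2[C@@H](CCCC2(C)C)[C@]1(C)Cc1cc(OCc3ccccc3)c(OCc3ccccc3)cc1OCOC | intermediate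
22 | aryllithium of 21, lithiated between the OMOM and OBn groups | C[C@@H]1CC=C2[C@@H](CCCC2(C)C)[C@]1(C)Cc1cc(OCc3ccccc3)c(OCc3ccccc3)c([Li])c1OCOC | intermediate
23 | 2,3-bis(benzyloxy)-6-(methoxymethoxy)-5-{[(1R,2R,8aS)-1,2,5,5-tetramethyl-1,2,3,5,6,7,8,8a-octahydronaphthalen-1-yl]methyl}benzaldehyde | C[C@@H]1CC=C2[C@@H](CCCC2(C)C)[C@]1(C)Cc1cc(OCc3ccccc3)c(OCc3ccccc3)c(C=O)c1OCOC | intermediate
24 | 2,3-bis(benzyloxy)-6-hydroxy-5-{[(1R,2R,8aS)-1,2,5,5-tetramethyl-1,2,3,5,6,7,8,8a-octahydronaphthalen-1-yl]methyl}benzaldehyde | C[C@@H]1CC=C2[C@@H](CCCC2(C)C)[C@]1(C)Cc1cc(OCc3ccccc3)c(OCc3ccccc3)c(C=O)c1O | intermediate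
25 | sodium 3,4-bis(benzyloxy)-2-formyl-6-{[(1R,2R,8aS)-1,2,5,5-tetramethyl-1,2,3,5,6,7,8,8a-octahydronaphthalen-1-yl]methyl}phenyl sulfate | C[C@@H]1CC=C2[C@@H](CCCC2(C)C)[C@]1(C)Cc1cc(OCc3ccccc3)c(OCc3ccccc3)c(C=O)c1OS(=O)(=O)[O-].[Na+] | intermediate
26 | 2,3-dihydroxy-6-(sulfooxy)-5-{[(1R,2R,8aS)-1,2,5,5-tetramethyl-1,2,3,5,6,7,8,8a-octahydronaphthalen-1-yl]methyl}benzaldehyde | C[C@@H]1CC=C2[C@@H](CCCC2(C)C)[C@]1(C)Cc1cc(O)c(O)c(C=O)c1OS(=O)(=O)O | target

Total steps: 15. Longest linear sequence: 12 steps (steps 1–5 and 9–15, from compound 1); the arene branch (steps 6–8) joins at step 9.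

Steps most likely to fail

Step 3. The oxyallyl cation may be captured by the fluoroalcohol or may alkylate the diene without ring closure, and the two cation termini may add in the opposite orientation. The fallback sets out from diene 3 and generates a symmetrical 1,3-dibromo-2-oxyallyl species reductively from 1,1,3,3-tetrabromopropan-2-one with Fe2(CO)9 in benzene at 60 °C (neutral, non-nucleophilic medium; no orientation issue in the cycloaddition). This should give rac-7,9-dibromo-4,4-dimethyl-1,2,3,4,6,7,9,9a-octahydro-8H-benzo[7]annulen-8-one F1. Favorskii contraction of F1 with aqueous NaOH, through the bromocyclopropanone F2, should give the same dienoic acid after separation from the isomer carrying the carboxyl group on C8. The route is rejoined at compound 8.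

Step 10. Facial selectivity of the methyl transfer to C8 relative to C10 may be poor, or the hindered enolate may be O-methylated. The fallback sets out from ketone 17 and replaces substrate control by ligand control: MeMgBr with catalytic CuBr·SMe2 and a Josiphos-type ferrocenyl diphosphine (antipode chosen to match the substrate bias) in t-BuOMe at −78 °C should give the bromomagnesium enolate F3, which is methylated with MeI/DMPU. The route is rejoined at compound 19.

Step 15. The aldehyde may be over-reduced, hydrogenolysis may stall on the sulfur-containing substrate, or the free hydrogen sulfate may hydrolyse. The fallback sets out from phenol 24 and carries the sulfate as a neutral diester. 2,2,2-Trichloroethyl chlorosulfate with Et3N/DMAP should give the aryl 2,2,2-trichloroethyl sulfate F4. BCl3 with pentamethylbenzene at −78 °C then removes both benzyl groups to give the catechol diester F5. Zn dust with ammonium formate in MeOH cleaves the trichloroethyl group, and cold acidification rejoins the route at compound 26.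

Further compounds
F1 | step 3 | rac-7,9-dibromo-4,4-dimethyl-1,2,3,4,6,7,9,9a-octahydro-8H-benzo[7]annulen-8-one | O=C1C(Br)CC=C2C(CCCC2(C)C)C1Br
F2 | step 3 | bromocyclopropanone bridging C8 and C9 (bromine on C9; racemic) | O=C1C2CC=C3C(CCCC3(C)C)C12Br
F3 | step 10 | bromomagnesium enolate of the (2R,8aR)-2,5,5-trimethyl-octahydronaphthalen-1-yl aryl ketone | C[C@@H]1CC=C2[C@@H](CCCC2(C)C)C1=C(O[Mg]Br)c1cc(OCc3ccccc3)c(OCc3ccccc3)cc1OCOC
F4 | step 15 | 3,4-bis(benzyloxy)-2-formyl-6-{[(1R,2R,8aS)-1,2,5,5-tetramethyl-1,2,3,5,6,7,8,8a-octahydronaphthalen-1-yl]methyl}phenyl 2,2,2-trichloroethyl sulfate | C[C@@H]1CC=C2[C@@H](CCCC2(C)C)[C@]1(C)Cc1cc(OCc3ccccc3)c(OCc3ccccc3)c(C=O)c1OS(=O)(=O)OCC(Cl)(Cl)Cl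
F5 | step 15 | 2-formyl-3,4-dihydroxy-6-{[(1R,2R,8aS)-1,2,5,5-tetramethyl-1,2,3,5,6,7,8,8a-octahydronaphthalen-1-yl]methyl}phenyl 2,2,2-trichloroethyl sulfate | C[C@@H]1CC=C2[C@@H](CCCC2(C)C)[C@]1(C)Cc1cc(O)c(O)c(C=O)c1OS(=O)(=O)OCC(Cl)(Cl)Cl
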